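**Retrosynthetic overview**
1. Target 13 ⇐ (Z)-maleic half-ester 12: one syn addition of H2 sets C2 and C3 together (new asymmetric hydrogenation, last step).
2. 12 ⇐ (Z)-enol triflate 10: the free carboxyl comes in as CO (hydroxycarbonylation), so acid and methyl ester are differentiated by construction.
3. 10 ⇐ β-keto ester 9 ⇐ aldol of ester 5 with aldehyde 6, then oxidation (C2–C3 bond).
4. 5 ⇐ 4-bromo-3-hydroxybenzaldehyde 1: silylation, Wittig, alkene reduction, Stille prenylation.
5. No ring is formed; both benzene rings are bought.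

Assumption: the SMILES is read as the (2R,3R) isomer, numbered C1 = free carboxyl, C2 = carbon bearing the 4-hydroxyphenyl group, C3 = carbon bearing the benzyl group, C4 = methyl ester carbon.

**Route**

Step 1
Reactants: 1 4-bromo-3-hydroxybenzaldehyde
Product: 2 4-bromo-3-[(triisopropylsilyl)oxy]benzaldehyde
Conditions: TIPSCl, imidazole, DMF, rt
Reagents that add atoms: chlorotri(propan-2-yl)silane (TIPSCl), CC(C)[Si](Cl)(C(C)C)C(C)C
Why: Imidazole-promoted silyl ether formation masks the phenol as a robust TIPS ether that survives the enolate, triflation and palladium steps and is removed by fluoride in step 9.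

Step 2
Reactants: 2 4-bromo-3-[(triisopropylsilyl)oxy]benzaldehyde
Product: 3 methyl (2E)-3-{4-bromo-3-[(triisopropylsilyl)oxy]phenyl}prop-2-enoate
Conditions: Ph3P=CHCO2Me, toluene, 70 °C
Reagents that add atoms: methyl (triphenylphosphoranylidene)acetate, COC(=O)C=P(c1ccccc1)(c1ccccc1)c1ccccc1
Why: Wittig olefination with a stabilised ylide gives the E cinnamate reliably, and its geometry is irrelevant because the alkene is saturated in step 3.

Step 3
Reactants: 3 methyl (2E)-3-{4-bromo-3-[(triisopropylsilyl)oxy]phenyl}prop-2-enoate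
Product: 4 methyl 3-{4-bromo-3-[(triisopropylsilyl)oxy]phenyl}propanoate
Conditions: H2 (4 atm), RhCl(PPh3)3 (5 mol %), THF/t-BuOH, 40 °C
Reagents that add atoms: none
Why: Homogeneous hydrogenation with RhCl(PPh3)3 reduces the conjugated disubstituted alkene without hydrogenolysis of the aryl bromide or loss of the silyl ether.

Step 4
Reactants: 4 methyl 3-{4-bromo-3-[(triisopropylsilyl)oxy]phenyl}propanoate
Product: 5 methyl 3-{4-(3-methylbut-2-en-1-yl)-3-[(triisopropylsilyl)oxy]phenyl}propanoate
Conditions: Bu3SnCH2CH=CMe2, Pd(PPh3)4 (5 mol %), DMF, 90 °C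
Reagents that add atoms: tributyl(3-methylbut-2-en-1-yl)stannane, CCCC[Sn](CCCC)(CCCC)CC=C(C)C
Why: Stille coupling, in which reductive elimination from the allyl(aryl)palladium intermediate occurs at the unsubstituted terminus to give the linear prenyl arene, with ester and silyl ether inert under the neutral conditions.

Step 5
Reactants: 5 methyl 3-{4-(3-methylbut-2-en-1-yl)-3-[(triisopropylsilyl)oxy]phenyl}propanoate; 6 4-[(tert-butyldimethylsilyl)oxy]benzaldehyde
Product: 8 methyl 3-{4-[(tert-butyldimethylsilyl)oxy]phenyl}-3-hydroxy-2-{[4-(3-methylbut-2-en-1-yl)-3-[(triisopropylsilyl)oxy]phenyl]methyl}propanoate (racemic diastereomer mixture), via lithium ester enolate 7 (not isolated)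
Conditions: LiN(iPr)2, THF, −78 °C; then 6, −78 °C; AcOH quench
Reagents that add atoms: none
Why: Kinetic ester enolate formation and aldol addition to a non-enolisable aryl aldehyde forms the C2–C3 bond, and no selectivity is needed because both new stereocentres are erased in steps 6 and 7.

Step 6
Reactants: 8 methyl 3-{4-[(tert-butyldimethylsilyl)oxy]phenyl}-3-hydroxy-2-{[4-(3-methylbut-2-en-1-yl)-3-[(triisopropylsilyl)oxy]phenyl]methyl}propanoate
Product: 9 methyl 3-{4-[(tert-butyldimethylsilyl)oxy]phenyl}-2-{[4-(3-methylbut-2-en-1-yl)-3-[(triisopropylsilyl)oxy]phenyl]methyl}-3-oxopropanoate (racemic)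
Conditions: Dess–Martin periodinane, CH2Cl2, 0 °C to rt
Reagents that add atoms: none
Why: Dess–Martin oxidation converts the benzylic secondary alcohol into the aryl ketone under neutral conditions that leave the prenyl alkene, the ester and both silyl ethers untouched.

Step 7
Reactants: 9 methyl 3-{4-[(tert-butyldimethylsilyl)oxy]phenyl}-2-{[4-(3-methylbut-2-en-1-yl)-3-[(triisopropylsilyl)oxy]phenyl]methyl}-3-oxopropanoate
Product: 10 methyl (2Z)-3-{4-[(tert-butyldimethylsilyl)oxy]phenyl}-2-{[4-(3-methylbut-2-en-1-yl)-3-[(triisopropylsilyl)oxy]phenyl]methyl}-3-{[(trifluoromethyl)sulfonyl]oxy}prop-2-enoate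
Conditions: Tf2O, LiOTf, Et3N, CH2Cl2, −20 to 0 °C
Reagents that add atoms: trifluoromethanesulfonic anhydride, O=S(=O)(OS(=O)(=O)C(F)(F)F)C(F)(F)F
Why: Chelation-controlled enol triflation of a β-keto ester, in which lithium bridges the enolate oxygen and the ester carbonyl so that O-sulfonylation gives the Z enol triflate (OTf cis to CO2Me, aryl cis to the benzyl group), fixing the alkene geometry that step 10 turns into the relative configuration.

Step 8
Reactants: 10 methyl (2Z)-3-{4-[(tert-butyldimethylsilyl)oxy]phenyl}-2-{[4-(3-methylbut-2-en-1-yl)-3-[(triisopropylsilyl)oxy]phenyl]methyl}-3-{[(trifluoromethyl)sulfonyl]oxy}prop-2-enoate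
Product: 11 (2Z)-2-{4-[(tert-butyldimethylsilyl)oxy]phenyl}-4-methoxy-3-{[4-(3-methylbut-2-en-1-yl)-3-[(triisopropylsilyl)oxy]phenyl]methyl}-4-oxobut-2-enoic acid
Conditions: CO (1 atm), Pd(OAc)2 (10 mol %), dppp (12 mol %), H2O, Et3N, DMF, 60 °C
Reagents that add atoms: carbon monoxide, [C-]#[O+]; water, O
Why: Palladium-catalysed hydroxycarbonylation of an enol triflate (oxidative addition to zerovalent palladium, CO insertion, hydrolysis of the acyl–palladium) proceeds with retention of alkene geometry, so the new free carboxyl ends up cis to the methyl ester and the two carboxyl groups are differentiated by construction.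

Step 9
Reactants: 11 (2Z)-2-{4-[(tert-butyldimethylsilyl)oxy]phenyl}-4-methoxy-3-{[4-(3-methylbut-2-en-1-yl)-3-[(triisopropylsilyl)oxy]phenyl]methyl}-4-oxobut-2-enoic acid
Product: 12 (2Z)-2-(4-hydroxyphenyl)-3-{[3-hydroxy-4-(3-methylbut-2-en-1-yl)phenyl]methyl}-4-methoxy-4-oxobut-2-enoic acid
Conditions: Bu4NF, AcOH (1:1), THF, 0 °C to rt
Reagents that add atoms: none
Why: Fluoride-mediated cleavage of both aryl silyl ethers, buffered with AcOH so that the methyl ester is not hydrolysed and the tetrasubstituted maleate neither isomerises nor shifts its double bond into the benzylic position.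

Step 10
Reactants: 12 (2Z)-2-(4-hydroxyphenyl)-3-{[3-hydroxy-4-(3-methylbut-2-en-1-yl)phenyl]methyl}-4-methoxy-4-oxobut-2-enoic acid
Product: 13 (2R,3R)-2-(4-hydroxyphenyl)-3-{[3-hydroxy-4-(3-methylbut-2-en-1-yl)phenyl]methyl}-4-methoxy-4-oxobutanoic acid
Conditions: H2 (100 atm), Ru(OAc)2[(S)-BINAP] (2 mol %), MeOH, 40 °C
Reagents that add atoms: none
Why: Proposed new method: carboxylate-directed asymmetric hydrogenation of a fully substituted, acyclic maleic acid monoester, in which the free acid exchanges with acetate on ruthenium, the tetrasubstituted C=C chelates through that carboxylate (helped by the cis ester carbonyl), and hydride insertion followed by Ru–C cleavage delivers both hydrogens to one face (the C2-Re/C3-Si face of 12), so that the Z geometry fixes the relative and the BINAP chirality the absolute configuration of both new centres in one step, while the prenyl alkene has no chelating handle and stays untouched and high pressure outruns β-hydride elimination; the closest known reaction type is the Ru(OAc)2(BINAP)-type directed hydrogenation of α,β-unsaturated carboxylic acids (including tetrasubstituted α-aryl acrylic acids) and of geraniol with its remote trisubstituted alkene retained, but a tetrasubstituted 2-aryl-3-alkyl maleic half-ester giving two vicinal stereocentres has not been shown, and the (S)-ligand is assigned only by analogy, its antipode being used if the sense of induction proves opposite.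

**Compound list**
1 | 4-bromo-3-hydroxybenzaldehyde | O=Cc1ccc(Br)c(O)c1 | starting material
2 | 4-bromo-3-[(triisopropylsilyl)oxy]benzaldehyde | O=Cc1ccc(Br)c(O[Si](C(C)C)(C(C)C)C(C)C)c1 | intermediate
3 | methyl (2E)-3-{4-bromo-3-[(triisopropylsilyl)oxy]phenyl}prop-2-enoate | COC(=O)/C=C/c1ccc(Br)c(O[Si](C(C)C)(C(C)C)C(C)C)c1 | intermediate
4 | methyl 3-{4-bromo-3-[(triisopropylsilyl)oxy]phenyl}propanoate | COC(=O)CCc1ccc(Br)c(O[Si](C(C)C)(C(C)C)C(C)C)c1 | intermediate
5 | methyl 3-{4-(3-methylbut-2-en-1-yl)-3-[(triisopropylsilyl)oxy]phenyl}propanoate | COC(=O)CCc1ccc(CC=C(C)C)c(O[Si](C(C)C)(C(C)C)C(C)C)c1 | intermediate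
6 | 4-[(tert-butyldimethylsilyl)oxy]benzaldehyde | O=Cc1ccc(O[Si](C)(C)C(C)(C)C)cc1 | starting material
7 | lithium ester enolate (lithium 1-methoxy-3-{4-(3-methylbut-2-en-1-yl)-3-[(triisopropylsilyl)oxy]phenyl}prop-1-en-1-olate; formed from 5, not isolated, enolate geometry not defined) | [Li+].[O-]C(OC)=CCc1ccc(CC=C(C)C)c(O[Si](C(C)C)(C(C)C)C(C)C)c1 | intermediate
8 | methyl 3-{4-[(tert-butyldimethylsilyl)oxy]phenyl}-3-hydroxy-2-{[4-(3-methylbut-2-en-1-yl)-3-[(triisopropylsilyl)oxy]phenyl]methyl}propanoate (racemic diastereomer mixture) | COC(=O)C(Cc1ccc(CC=C(C)C)c(O[Si](C(C)C)(C(C)C)C(C)C)c1)C(O)c1ccc(O[Si](C)(C)C(C)(C)C)cc1 | intermediate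
9 | methyl 3-{4-[(tert-butyldimethylsilyl)oxy]phenyl}-2-{[4-(3-methylbut-2-en-1-yl)-3-[(triisopropylsilyl)oxy]phenyl]methyl}-3-oxopropanoate (racemic) | COC(=O)C(Cc1ccc(CC=C(C)C)c(O[Si](C(C)C)(C(C)C)C(C)C)c1)C(=O)c1ccc(O[Si](C)(C)C(C)(C)C)cc1 | intermediate
10 | methyl (2Z)-3-{4-[(tert-butyldimethylsilyl)oxy]phenyl}-2-{[4-(3-methylbut-2-en-1-yl)-3-[(triisopropylsilyl)oxy]phenyl]methyl}-3-{[(trifluoromethyl)sulfonyl]oxy}prop-2-enoate (OTf cis to CO2Me) | COC(=O)/C(Cc1ccc(CC=C(C)C)c(O[Si](C(C)C)(C(C)C)C(C)C)c1)=C(\OS(=O)(=O)C(F)(F)F)c1ccc(O[Si](C)(C)C(C)(C)C)cc1 | intermediate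
11 | (2Z)-2-{4-[(tert-butyldimethylsilyl)oxy]phenyl}-4-methoxy-3-{[4-(3-methylbut-2-en-1-yl)-3-[(triisopropylsilyl)oxy]phenyl]methyl}-4-oxobut-2-enoic acid (carboxyl groups cis) | COC(=O)/C(Cc1ccc(CC=C(C)C)c(O[Si](C(C)C)(C(C)C)C(C)C)c1)=C(\C(=O)O)c1ccc(O[Si](C)(C)C(C)(C)C)cc1 | intermediate
12 | (2Z)-2-(4-hydroxyphenyl)-3-{[3-hydroxy-4-(3-methylbut-2-en-1-yl)phenyl]methyl}-4-methoxy-4-oxobut-2-enoic acid (carboxyl groups cis) | COC(=O)/C(Cc1ccc(CC=C(C)C)c(O)c1)=C(\C(=O)O)c1ccc(O)cc1 | intermediate
13 | (2R,3R)-2-(4-hydroxyphenyl)-3-{[3-hydroxy-4-(3-methylbut-2-en-1-yl)phenyl]methyl}-4-methoxy-4-oxobutanoic acid | COC(=O)[C@H](Cc1ccc(CC=C(C)C)c(O)c1)[C@@H](C(=O)O)c1ccc(O)cc1 | target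

**Step count**
Total step count: 10. Longest linear sequence: 10 steps (1 to 13).

**Steps most likely to fail**

Step 10 (the proposed new hydrogenation). The tetrasubstituted, doubly conjugated alkene may turn over slowly, may give low enantioselectivity, or may leak to the other diastereomer through β-hydride elimination and double-bond migration. The fallback uses known chemistry, sets out from 12 and comes back to the route at 13. Hydrogenation of 12 with the achiral directed catalyst [Rh(nbd)(dppb)]BF4 (H2 50 atm, CH2Cl2/MeOH, rt) adds H2 cis to the Z alkene and so gives only one enantiomeric pair. This is racemic material made up of 13 and its mirror image (2S,3S)-2-(4-hydroxyphenyl)-3-{[3-hydroxy-4-(3-methylbut-2-en-1-yl)phenyl]methyl}-4-methoxy-4-oxobutanoic acid F1. Preparative chiral SFC on a polysaccharide phase then separates 13 from F1. The yield is capped at 50 %, and this fallback helps only if the failure is one of selectivity; it does not help if the alkene resists homogeneous hydrogenation altogether.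

Step 4 (Stille prenylation). Oxidative addition next to the bulky silyl ether may be sluggish, or the stannane may transfer through its γ-carbon to give the 1,1-dimethylallyl isomer. The fallback sets out from 4 and comes back at 5. Suzuki–Miyaura allylation with allylB(pin) (Pd(OAc)2, SPhos, K3PO4, THF/H2O, 60 °C) has no regiochemical ambiguity and gives methyl 3-{4-(prop-2-en-1-yl)-3-[(triisopropylsilyl)oxy]phenyl}propanoate F2. Cross-metathesis of F2 with 2-methylbut-2-ene (second-generation Grubbs catalyst, RuCl2(=CHPh)(PCy3)(H2IMes), CH2Cl2, 40 °C) then builds the prenyl group and delivers 5.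

Step 8 (hydroxycarbonylation). Water and Et3N may hydrolyse the enol triflate back to 9 faster than the hindered vinyl–palladium species inserts CO. The fallback sets out from 10 and comes back at 12, bypassing 11. Anhydrous alkoxycarbonylation (CO 1 atm, Pd(OAc)2, dppp, 2-(trimethylsilyl)ethanol, Et3N, DMF, 60 °C) gives the neutral mixed diester 4-methyl 1-[2-(trimethylsilyl)ethyl] (2Z)-2-{4-[(tert-butyldimethylsilyl)oxy]phenyl}-3-{[4-(3-methylbut-2-en-1-yl)-3-[(triisopropylsilyl)oxy]phenyl]methyl}but-2-enedioate F3. Bu4NF in THF (0 °C to rt, acidic work-up) then removes the 2-(trimethylsilyl)ethyl ester and both aryl silyl ethers in one operation to give 12.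

**Further compounds**
F1 | step 10 | (2S,3S)-2-(4-hydroxyphenyl)-3-{[3-hydroxy-4-(3-methylbut-2-en-1-yl)phenyl]methyl}-4-methoxy-4-oxobutanoic acid | COC(=O)[C@@H](Cc1ccc(CC=C(C)C)c(O)c1)[C@H](C(=O)O)c1ccc(O)cc1
F2 | step 4 | methyl 3-{4-(prop-2-en-1-yl)-3-[(triisopropylsilyl)oxy]phenyl}propanoate | COC(=O)CCc1ccc(CC=C)c(O[Si](C(C)C)(C(C)C)C(C)C)c1
F3 | step 8 | 4-methyl 1-[2-(trimethylsilyl)ethyl] (2Z)-2-{4-[(tert-butyldimethylsilyl)oxy]phenyl}-3-{[4-(3-methylbut-2-en-1-yl)-3-[(triisopropylsilyl)oxy]phenyl]methyl}but-2-enedioate | COC(=O)/C(Cc1ccc(CC=C(C)C)c(O[Si](C(C)C)(C(C)C)C(C)C)c1)=C(\C(=O)OCC[Si](C)(C)C)c1ccc(O[Si](C)(C)C(C)(C)C)cc1
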